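## Retrosynthetic overview

1. Target ⇐ Yamaguchi angeloylation of the C4 alcohol; the C8 angelate comes from Mitsunobu inversion of the 8-epi allylic alcohol, which comes from Luche reduction of a bicyclic enone.
2. Bicyclic enone ⇐ key step: a one-flask cationic (5+2) annulation of an acyclic 2-ethoxypentadienyl cation with a tethered aldehyde enol silane. The cyclopentane closes first (C3a–C8a bond), the cycloheptenone second (C4–C5 bond).
3. Acyclic precursor ⇐ (E)-1-ethoxy-3-methylbutadienyl metal (from prenal diethyl acetal) added to the methyl ketone of a keto aldehyde.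
4. Keto aldehyde ⇐ ozonolysis of silylated (S)-terpinen-4-ol, which supplies the C3 carbinol centre that steers all the others.

Locants in names follow azulene numbering: C3 = C(OH)(iPr), C3a–H and C8a–CH3 = ring fusion, C4 and C8 = ester carbons, C6=C7 = ring alkene.

Assumption: (S)-(+)-terpinen-4-ol is bought enantiopure (≥98% ee); a lot of lower ee would be upgraded before use.

## Route

Step 1
Reactants: 1 (S)-(+)-terpinen-4-ol
Product: 2 triethyl{[(1S)-4-methyl-1-(propan-2-yl)cyclohex-3-en-1-yl]oxy}silane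
Conditions: TESOTf, 2,6-lutidine, CH2Cl2, 0 °C
Reagents that add atoms: triethylsilyl trifluoromethanesulfonate, CC[Si](CC)(CC)OS(=O)(=O)C(F)(F)F
Why: Silyl triflate O-silylation of the tertiary alcohol; it blocks retro-aldol and β-elimination of the later β-oxy aldehyde and stops the oxygen from trapping the cation in step 4, with the stereocentre untouched.

Step 2
Reactants: 2 triethyl{[(1S)-4-methyl-1-(propan-2-yl)cyclohex-3-en-1-yl]oxy}silane
Product: 3 (3S)-6-oxo-3-(propan-2-yl)-3-[(triethylsilyl)oxy]heptanal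
Conditions: O3, CH2Cl2, −78 °C; then PPh3, −78 °C → rt
Reagents that add atoms: ozone, [O-][O+]=O
Why: Criegee ozonolysis of the only alkene with reductive work-up gives the methyl ketone and the aldehyde, each on its own arm of the intact carbinol centre.

Step 3
Reactants: 3 (3S)-6-oxo-3-(propan-2-yl)-3-[(triethylsilyl)oxy]heptanal; 4 1,1-diethoxy-3-methylbut-2-ene
Product: 8 (3S,7E)-7-ethoxy-6-hydroxy-6,9-dimethyl-3-(propan-2-yl)-3-[(triethylsilyl)oxy]deca-7,9-dienal (C6 epimers), via ethoxydiene 5 (not isolated), via dienylpotassium 6 (not isolated), via titanium hemiaminal 7 (not isolated)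
Conditions: 4, n-BuLi/t-BuOK, THF, −95 °C; 3, Ti(NEt2)4, THF, −78 °C; combine, −78 °C; aq. NaHCO3
Reagents that add atoms: none
Why: Schlosser-base 1,4-elimination and α-metalation of the unsaturated acetal gives the (E)-alkoxydienyl metal, which reacts with retention, while the aldehyde is masked in situ as its titanium amide adduct so that 1,2-addition occurs only at the methyl ketone; the new C6 carbinol centre is a mixture that is ionised in step 4, and the 7E geometry (C6 cis to the isopropenyl carbon) needed there is fixed here.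

Step 4
Reactants: 8 (3S,7E)-7-ethoxy-6-hydroxy-6,9-dimethyl-3-(propan-2-yl)-3-[(triethylsilyl)oxy]deca-7,9-dienal
Product: 13 (3R,3aS,4S,8aS)-4-[(tert-butyldimethylsilyl)oxy]-6,8a-dimethyl-3-(propan-2-yl)-3-[(triethylsilyl)oxy]-2,3,3a,4,5,8a-hexahydroazulen-8(1H)-one, via silyl enol ether 9 (not isolated), via pentadienyl cation 10 (not isolated), via cyclopentyl oxocarbenium ion 11 (not isolated), via bicyclic oxocarbenium ion 12 (not isolated)
Conditions: TBSOTf, Et3N, CH2Cl2, −78 °C; then TMSOTf, −78 → −40 °C; aq. NaHCO3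
Reagents that add atoms: tert-butyldimethylsilyl trifluoromethanesulfonate, CC(C)(C)[Si](C)(C)OS(=O)(=O)C(F)(F)F; water, O
Why: Proposed new method: TMSOTf ionises the tertiary dienylic alcohol to a U-shaped 2-ethoxypentadienyl cation that is trapped 5-exo by the tethered aldehyde enol silane (SN1 alkylation of a silyl enol ether; the inside-alkoxy/anti-isopropyl conformer at C3 and placement of the new aldehyde carbon anti to the bulky dienyl group set C3a and C8a as the trans ring fusion), and the resulting silyloxocarbenium ion is then captured at the γ-carbon of the (E)-dienol ether (7-ring vinylogous Mukaiyama aldol, α-attack being 5-enolendo-disfavoured, OTBS pseudo-equatorial setting C4) before water hydrolyses the O-ethyl oxocarbenium ion to the enone; this stepwise cationic (5+2) annulation is closest to Nicholas-cation/enol-silane (5+2) annulations, oxidopyrylium (5+2) cycloadditions and oxyallyl (4+3) cycloadditions.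

Step 5
Reactants: 13 (3R,3aS,4S,8aS)-4-[(tert-butyldimethylsilyl)oxy]-6,8a-dimethyl-3-(propan-2-yl)-3-[(triethylsilyl)oxy]-2,3,3a,4,5,8a-hexahydroazulen-8(1H)-one
Product: 14 (3R,3aS,4S,8S,8aS)-4-[(tert-butyldimethylsilyl)oxy]-6,8a-dimethyl-3-(propan-2-yl)-3-[(triethylsilyl)oxy]-1,2,3,3a,4,5,8,8a-octahydroazulen-8-ol
Conditions: NaBH4, CeCl3·7H2O, MeOH, −78 °C
Reagents that add atoms: none
Why: Luche 1,2-reduction of the β,β-disubstituted enone; hydride adds axially from the face opposite the axial angular methyl (as with ketones next to angular methyls in steroids), giving the 8S alcohol with OH cis to that methyl.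

Step 6
Reactants: 14 (3R,3aS,4S,8S,8aS)-4-[(tert-butyldimethylsilyl)oxy]-6,8a-dimethyl-3-(propan-2-yl)-3-[(triethylsilyl)oxy]-1,2,3,3a,4,5,8,8a-octahydroazulen-8-ol; 15 angelic acid
Product: 16 (3R,3aS,4S,8R,8aS)-4-[(tert-butyldimethylsilyl)oxy]-6,8a-dimethyl-3-(propan-2-yl)-3-[(triethylsilyl)oxy]-1,2,3,3a,4,5,8,8a-octahydroazulen-8-yl (2Z)-2-methylbut-2-enoate
Conditions: PPh3, DIAD, toluene, 0 °C → rt
Reagents that add atoms: none
Why: Mitsunobu esterification with SN2 inversion at the activated allylic carbinol (carboxylate enters axially, anti to the angular methyl) installs the angelate with the required 8R configuration; the pre-formed betaine leaves no free phosphine to isomerise the Z acid.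

Step 7
Reactants: 16 (3R,3aS,4S,8R,8aS)-4-[(tert-butyldimethylsilyl)oxy]-6,8a-dimethyl-3-(propan-2-yl)-3-[(triethylsilyl)oxy]-1,2,3,3a,4,5,8,8a-octahydroazulen-8-yl (2Z)-2-methylbut-2-enoate
Product: 17 (3R,3aS,4S,8R,8aS)-3,4-dihydroxy-6,8a-dimethyl-3-(propan-2-yl)-1,2,3,3a,4,5,8,8a-octahydroazulen-8-yl (2Z)-2-methylbut-2-enoate
Conditions: HF·pyridine, pyridine, THF, 0 °C → rt
Reagents that add atoms: none
Why: Fluoride-driven desilylation removes both silyl ethers under mildly acidic conditions that spare the allylic ester; an 8→4 acyl shift would be harmless because both esters of the target are the same.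

Step 8
Reactants: 17 (3R,3aS,4S,8R,8aS)-3,4-dihydroxy-6,8a-dimethyl-3-(propan-2-yl)-1,2,3,3a,4,5,8,8a-octahydroazulen-8-yl (2Z)-2-methylbut-2-enoate; 15 angelic acid
Product: 18 (3R,3aS,4S,8R,8aS)-3-hydroxy-6,8a-dimethyl-3-(propan-2-yl)-1,2,3,3a,4,5,8,8a-octahydroazulene-4,8-diyl bis[(2Z)-2-methylbut-2-enoate]
Conditions: 2,4,6-Cl3C6H2COCl, Et3N, toluene, rt; then 17, 80 °C
Reagents that add atoms: none
Why: Yamaguchi esterification through the mixed anhydride acylates the secondary C4 alcohol with retention while the tertiary C3 alcohol stays free, and running it without DMAP avoids angelate-to-tiglate isomerisation.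

## Compound list

1 | (S)-(+)-terpinen-4-ol, (1S)-4-methyl-1-(propan-2-yl)cyclohex-3-en-1-ol | CC1=CC[C@](O)(C(C)C)CC1 | starting material
2 | triethyl{[(1S)-4-methyl-1-(propan-2-yl)cyclohex-3-en-1-yl]oxy}silane | CC1=CC[C@](O[Si](CC)(CC)CC)(C(C)C)CC1 | intermediate
3 | (3S)-6-oxo-3-(propan-2-yl)-3-[(triethylsilyl)oxy]heptanal | O=CC[C@](O[Si](CC)(CC)CC)(C(C)C)CCC(C)=O | intermediate
4 | 1,1-diethoxy-3-methylbut-2-ene (prenal diethyl acetal) | CCOC(OCC)C=C(C)C | starting material
5 | (1E)-1-ethoxy-3-methylbuta-1,3-diene | CCO/C=C/C(C)=C | intermediate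
6 | [(1Z)-1-ethoxy-3-methylbuta-1,3-dien-1-yl]potassium (metal cis to the isopropenyl group) | CCO/C([K])=C/C(C)=C | intermediate
7 | tris(diethylamido)titanium hemiaminal of 3 at the aldehyde carbon (C1 epimers) | CCN(CC)C(C[C@](O[Si](CC)(CC)CC)(C(C)C)CCC(C)=O)O[Ti](N(CC)CC)(N(CC)CC)N(CC)CC | intermediate
8 | (3S,7E)-7-ethoxy-6-hydroxy-6,9-dimethyl-3-(propan-2-yl)-3-[(triethylsilyl)oxy]deca-7,9-dienal (C6 epimers) | O=CC[C@](O[Si](CC)(CC)CC)(C(C)C)CCC(C)(O)/C(OCC)=C\C(C)=C | intermediate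
9 | (1E,3R,7E)-1-[(tert-butyldimethylsilyl)oxy]-7-ethoxy-6,9-dimethyl-3-(propan-2-yl)-3-[(triethylsilyl)oxy]deca-1,7,9-trien-6-ol (C6 epimers) | CC(C)(C)[Si](C)(C)O/C=C/[C@](O[Si](CC)(CC)CC)(C(C)C)CCC(C)(O)/C(OCC)=C\C(C)=C | intermediate
10 | 2-ethoxypentadienyl cation (cation at C6 of 9) triflate | CC(C)(C)[Si](C)(C)O/C=C/[C@](O[Si](CC)(CC)CC)(C(C)C)CC[C+](C)/C(OCC)=C\C(C)=C.[O-]S(=O)(=O)C(F)(F)F | intermediate
11 | cyclopentyl silyloxocarbenium triflate: ring methyl and CH=O+TBS cis, dienyl and CH=O+TBS trans, OTES and CH=O+TBS cis | C=C(C)/C=C(OCC)\[C@@]1(C)CC[C@@](O[Si](CC)(CC)CC)(C(C)C)[C@@H]1C=[O+][Si](C)(C)C(C)(C)C.[O-]S(=O)(=O)C(F)(F)F | intermediate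
12 | bicyclic O-ethyl oxocarbenium triflate (13 ethylated on the carbonyl oxygen) | CC(C)(C)[Si](C)(C)O[C@H]1CC(C)=CC(=[O+]CC)[C@@]2(C)CC[C@@](O[Si](CC)(CC)CC)(C(C)C)[C@H]12.[O-]S(=O)(=O)C(F)(F)F | intermediate
13 | (3R,3aS,4S,8aS)-4-[(tert-butyldimethylsilyl)oxy]-6,8a-dimethyl-3-(propan-2-yl)-3-[(triethylsilyl)oxy]-2,3,3a,4,5,8a-hexahydroazulen-8(1H)-one | CC(C)(C)[Si](C)(C)O[C@H]1CC(C)=CC(=O)[C@@]2(C)CC[C@@](O[Si](CC)(CC)CC)(C(C)C)[C@H]12 | intermediate
14 | (3R,3aS,4S,8S,8aS)-4-[(tert-butyldimethylsilyl)oxy]-6,8a-dimethyl-3-(propan-2-yl)-3-[(triethylsilyl)oxy]-1,2,3,3a,4,5,8,8a-octahydroazulen-8-ol | CC(C)(C)[Si](C)(C)O[C@H]1CC(C)=C[C@H](O)[C@@]2(C)CC[C@@](O[Si](CC)(CC)CC)(C(C)C)[C@H]12 | intermediate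
15 | angelic acid, (2Z)-2-methylbut-2-enoic acid | C/C=C(/C)C(=O)O | starting material
16 | (3R,3aS,4S,8R,8aS)-4-[(tert-butyldimethylsilyl)oxy]-6,8a-dimethyl-3-(propan-2-yl)-3-[(triethylsilyl)oxy]-1,2,3,3a,4,5,8,8a-octahydroazulen-8-yl (2Z)-2-methylbut-2-enoate | CC(C)(C)[Si](C)(C)O[C@H]1CC(C)=C[C@@H](OC(=O)/C(C)=C\C)[C@@]2(C)CC[C@@](O[Si](CC)(CC)CC)(C(C)C)[C@H]12 | intermediate
17 | (3R,3aS,4S,8R,8aS)-3,4-dihydroxy-6,8a-dimethyl-3-(propan-2-yl)-1,2,3,3a,4,5,8,8a-octahydroazulen-8-yl (2Z)-2-methylbut-2-enoate | O[C@H]1CC(C)=C[C@@H](OC(=O)/C(C)=C\C)[C@@]2(C)CC[C@@](O)(C(C)C)[C@H]12 | intermediate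
18 | (3R,3aS,4S,8R,8aS)-3-hydroxy-6,8a-dimethyl-3-(propan-2-yl)-1,2,3,3a,4,5,8,8a-octahydroazulene-4,8-diyl bis[(2Z)-2-methylbut-2-enoate] | C/C=C(/C)C(=O)O[C@H]1CC(C)=C[C@@H](OC(=O)/C(C)=C\C)[C@@]2(C)CC[C@@](O)(C(C)C)[C@H]12 | target

## Step count and risks

Total step count: 8. Longest linear sequence: 8 steps (1 → 18); 4 and 15 are bought.

The three steps most likely to fail:

Step 4 (cationic two-ring annulation). The U-shaped alkoxypentadienyl cation can close by a Nazarov-type 4π electrocyclisation, lose a proton, or be trapped at oxygen before the enol silane reaches it. The seven-membered ring may also fail to close, or C8a or C4 may form with the wrong configuration. The fallback sets out from 8 and comes back at 13. 8 is converted into its TBS enol ether as in step 4 but ionised with the weak Lewis acid ZnBr2 at −78 °C and quenched with dilute aqueous acid once the cyclopentane has formed. This gives (1R,2S,5R)-2-methyl-2-(3-methylbut-2-enoyl)-5-(propan-2-yl)-5-[(triethylsilyl)oxy]cyclopentane-1-carbaldehyde F1. The seven-membered ring is then closed in a separate operation by a γ-selective intramolecular vinylogous aldol addition (ATPH, LTMP, toluene/THF, −78 °C) to (3R,3aS,4S,8aS)-4-hydroxy-6,8a-dimethyl-3-(propan-2-yl)-3-[(triethylsilyl)oxy]-2,3,3a,4,5,8a-hexahydroazulen-8(1H)-one F2. Silylation (TBSOTf, 2,6-lutidine) gives 13.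

Step 6 (Mitsunobu inversion next to a quaternary carbon). SN2' attack, elimination to the diene, or ionisation with loss of stereochemistry may compete.

Step 3 (ketone-selective addition beside a free aldehyde). The titanium masking may be incomplete, and the basic dienyl metal may enolise the methyl ketone. The fallback sets out from 2 and comes back at 8. 2 is ozonised in CH2Cl2/MeOH and the methoxy hydroperoxide is dehydrated with Ac2O/Et3N, so the aldehyde carbon emerges as an ester: methyl (3S)-6-oxo-3-(propan-2-yl)-3-[(triethylsilyl)oxy]heptanoate F3. Reagent 6 adds to the ketone of F3 at −78 °C, the ester being inert, to give methyl (3S,7E)-7-ethoxy-6-hydroxy-6,9-dimethyl-3-(propan-2-yl)-3-[(triethylsilyl)oxy]deca-7,9-dienoate F4. DIBAL-H (toluene, −78 °C) reduces the ester to the aldehyde 8.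

## Further compounds

F1 | step 4 | (1R,2S,5R)-2-methyl-2-(3-methylbut-2-enoyl)-5-(propan-2-yl)-5-[(triethylsilyl)oxy]cyclopentane-1-carbaldehyde | CC(C)=CC(=O)[C@@]1(C)CC[C@@](O[Si](CC)(CC)CC)(C(C)C)[C@@H]1C=O
F2 | step 4 | (3R,3aS,4S,8aS)-4-hydroxy-6,8a-dimethyl-3-(propan-2-yl)-3-[(triethylsilyl)oxy]-2,3,3a,4,5,8a-hexahydroazulen-8(1H)-one | O[C@H]1CC(C)=CC(=O)[C@@]2(C)CC[C@@](O[Si](CC)(CC)CC)(C(C)C)[C@H]12
F3 | step 3 | methyl (3S)-6-oxo-3-(propan-2-yl)-3-[(triethylsilyl)oxy]heptanoate | COC(=O)C[C@](O[Si](CC)(CC)CC)(C(C)C)CCC(C)=O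
F4 | step 3 | methyl (3S,7E)-7-ethoxy-6-hydroxy-6,9-dimethyl-3-(propan-2-yl)-3-[(triethylsilyl)oxy]deca-7,9-dienoate (C6 epimers) | COC(=O)C[C@](O[Si](CC)(CC)CC)(C(C)C)CCC(C)(O)/C(OCC)=C\C(C)=C
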